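(The data stem from a simulated flask for substances that don't exist; the scatter is artificial.)

Slowness in these flasks has two seats: solid substrate enters solution over days, and free catalyst then turns the dissolved starting material into product at a pace I take as proportional to its loading, though the two earlier runs differ in temperature as well.

| setting | summer | midnight | south-west | north-east | south | east | west |
|---|---|---|---|---|---|---|---|
| solid substrate | 0.10 M | 0.10 M | 0.10 M | 0.10 M | 0.10 M | 0.10 M | 0.10 M |
| free catalyst | 0.028 mol% | 0.58 mol% | 0.1 mol% | 0.03 mol% | 0.025 mol% | 0.4 mol% | 0.2 mol% |
| temperature | 35 °C | 46 °C | 40 °C | 40 °C | 40 °C | 40 °C | 40 °C |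
| remark | run made earlier | run made earlier |  |  |  |  |  |
| time |  |  | 5.0 d | 5.0 d | 5.0 d | 5.0 d | 5.0 d |

| run | time / d | product / % | solid substrate / % |
|---|---|---|---|
| summer | 0.208 | 1 | 90 |
| summer | 0.417 | 2 | 83 |
| summer | 0.625 | 1 | 80 |
| summer | 1.25 | 3 | 60 |
| summer | 2.50 | 7 | 43 |
| midnight | 0.208 | 3 | 90 |
| midnight | 0.417 | 7 | 84 |
| midnight | 0.625 | 21 | 75 |
| midnight | 1.25 | 44 | 43 |
| midnight | 2.50 | 94 | 1 |

(scatter of a reading: 1.5 percentage points)

* the flasks by amount of product, in percent of the solid substrate charged, highest first, at 5.0 d (south-west / north-east / south / east / west)
* the amount of product, in percent of the solid substrate charged of the flask you put first, at 5.0 d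
* the amount of product, in percent of the solid substrate charged of the flask you put last, at 5.0 d

- a species is counted by the solid substrate in it: one spent catalyst counts as two
- given per volume of solution although it is solid: solid substrate
- the numbers in the tables scatter with a standard deviation of 1.5 percentage points
- on the list of suspects stand: starting material + free catalyst <-> catalyst intermediate A; catalyst intermediate A -> catalyst intermediate B; catalyst intermediate B -> free catalyst + product; catalyst intermediate A + product -> spent catalyst; solid substrate <-> starting material
- at the start none of the solid substrate is in solution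
- what has only dissolved of solid substrate counts as not reacted

I read the two tables column against column, taking what is neither solid nor product as dissolved starting material. In the summer run that is 37.0 % at 1.25 d and 50.0 % at 2.50 d; in the midnight run it is 13.0 % and 5.00 %. Summing these curves over time with straight lines from zero gives 0.775 d and 0.194 d in units of the whole charge, and the last product readings divided by these give rate constants of 0.0903 d⁻¹ and 4.85 d⁻¹.

I divide each by its loading and take the geometric mean, as 40 °C lies near the middle of 35 °C and 46 °C. This gives for east the drain time, the pseudo-first-order time constant of dissolved starting material at a given loading: 0.481 d.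

In this reckoning, with temperature and solid substrate the same in the five flasks, the drain time goes inversely with loading, so I rank them by falling loading, with east highest and south lowest.

The midnight solid stood at 1 % by 2.50 d, and I let east's solid last as long. Feeding east's charge over that time holds about 19.3 % dissolved, which in my reckoning then decays to 0.107 % by 5.0 d, so I expect 99.9 % product in east. South's drain time is 7.70 d, longer than the 5.0 d allowed. With the summer curve held at 50.0 % after its last reading, I expect 26.3 % there.

The forecast, saying “More catalyst always gives more product”, gives east > west > south-west > north-east > south, with 96 % in east and 22 % in south: my order, but lower figures than mine.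

The flasks give east > west > south-west > north-east > south, with 99.7 % in east and 26.1 % in south.

    starting material + free catalyst ⇌ catalyst intermediate A (K = 3.90 L mol⁻¹, k = 0.0660 L mol⁻¹ s⁻¹, Ea = 54.0 kJ mol⁻¹, ΔH = 5.00 kJ mol⁻¹)
    catalyst intermediate A → catalyst intermediate B (k = 0.180 s⁻¹, Ea = 76.0 kJ mol⁻¹)
    catalyst intermediate B → free catalyst + product (k = 0.950 s⁻¹, Ea = 68.0 kJ mol⁻¹)
    catalyst intermediate A + product → spent catalyst (k = 0.00150 L mol⁻¹ s⁻¹, Ea = 74.0 kJ mol⁻¹)
    solid substrate ⇌ starting material, rate k5*(cs5 - [starting material]) while solid is left; crystals form when [starting material] > cs5 (solubility = 0.0620 M, k = 9.40 × 10⁻⁶ s⁻¹)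
    (constants at 40 °C)

East holds 0.213 % starting material at 5.00 d, against the 0.107 % I reckoned. Its neighbour differs by one setting, 0.24 mol% of free catalyst instead of 0.4 mol%. The drain time there is 0.802 d, longer than east's, the dissolved amount held is 32.1 %, and the same decay from 2.50 d to 5.0 d leaves 1.42 %. The neighbouring flask itself ends with 3.0 % unreacted and 97.0 % product.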